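**Strategy.** Ring C is cut at three bonds around its carbonyl. C4 is a single carbonyl carbon lying between C4a of ring A and C3, so it can come from carbon monoxide, while O1–C2 comes from a phenol adding to an alkyne. One palladium-catalysed operation joins 2-iodo-5-methoxyresorcinol, CO and the MOM-protected ring B arylacetylene and closes the pyranone. Because ring A is a symmetric resorcinol iodinated between its hydroxyls, no regiochemical issue arises, and the hydroxyl left over becomes the chelated 5-OH that later steers iodine to C6. The C3 prenyl and C6 ketone side chains are added afterwards to the flavone.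

Key step: step 4

Remark: the target has no stereocentre, and the C6 side chain is taken as the open keto form drawn in the SMILES.

Step 1
Reactants: 1 5-methoxybenzene-1,3-diol
Product: 2 2-iodo-5-methoxybenzene-1,3-diol
Conditions: I2 (1.0 equiv), NaHCO3, THF/H2O (1:1), 0 °C to rt
Reagents that add atoms: iodine, II
Why: Electrophilic aromatic iodination of the phenoxide under bicarbonate buffering should place iodine between the two hydroxyls, by analogy with the iodination of resorcinol to its 2-iodo derivative, and one equivalent of I2 at 0 °C limits over-iodination.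

Step 2
Reactants: 3 2,4-dihydroxybenzaldehyde
Product: 4 2,4-bis(methoxymethoxy)benzaldehyde
Conditions: MOMCl (3 equiv), K2CO3, acetone, reflux
Reagents that add atoms: chloromethyl methyl ether (MOMCl), COCCl
Why: Williamson-type O-alkylation of both phenols, run in refluxing acetone so that the hydrogen-bonded 2-hydroxyl is alkylated as well as the 4-hydroxyl.

Step 3
Reactants: 4 2,4-bis(methoxymethoxy)benzaldehyde
Product: 6 1-ethynyl-2,4-bis(methoxymethoxy)benzene, via diazoalkene 5 (not isolated)
Conditions: dimethyl (1-diazo-2-oxopropyl)phosphonate, K2CO3, MeOH, rt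
Reagents that add atoms: dimethyl (1-diazo-2-oxopropyl)phosphonate, CC(=O)C(=[N+]=[N-])P(=O)(OC)OC
Why: Ohira–Bestmann (Seyferth–Gilbert) homologation, in which methanolysis unmasks dimethyl (diazomethyl)phosphonate, its anion adds to the aldehyde and collapses in Horner–Wadsworth–Emmons fashion to diazoalkene 5, and loss of N2 with a 1,2-hydride shift gives the terminal alkyne under conditions that spare the MOM ethers.

Step 4
Reactants: 2 2-iodo-5-methoxybenzene-1,3-diol; 6 1-ethynyl-2,4-bis(methoxymethoxy)benzene; 7 carbon monoxide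
Product: 10 2-[2,4-bis(methoxymethoxy)phenyl]-5-hydroxy-7-methoxy-4H-chromen-4-one, via ynone 8 (not isolated), via enaminone 9 (not isolated)
Conditions: PdCl2(PPh3)2 (5 mol%), CO (20 bar), Et2NH (solvent and base), 120 °C, autoclave
Reagents that add atoms: none
Why: Zerovalent palladium, formed in situ from PdCl2(PPh3)2, inserts into the C–I bond of 2, CO insertion gives an aroylpalladium iodide, and amine-assisted transfer of the alkynyl group of 6 followed by reductive elimination should deliver ynone 8 (bonds C4a–C4 and C4–C3). Diethylamine then adds to the ynone to give enaminone 9, and one of the two equivalent phenol oxygens attacks the amine-bearing carbon and expels the amine, forming O1–C2. The closest known reaction is the palladium-catalysed carbonylative Sonogashira annulation of o-iodophenols with terminal alkynes to flavones. Ring C closes by a 6-endo addition–elimination (6-endo-trig on 9, equivalent to 6-endo-dig on 8), and no stereocentre is formed. Two selectivities are needed: carbonylation ahead of direct alkynylation, secured by CO pressure and the absence of copper, and the pyranone ahead of the 5-exo aurone, secured by the secondary amine, which turns the ynone into an enaminone whose electrophilic carbon is C2. Ring A regiochemistry cannot arise because 2 is symmetric about its C–I axis, so either hydroxyl gives the same product and the other remains as the chelated 5-hydroxyl.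

Step 5
Reactants: 10 2-[2,4-bis(methoxymethoxy)phenyl]-5-hydroxy-7-methoxy-4H-chromen-4-one
Product: 11 2-[2,4-bis(methoxymethoxy)phenyl]-5-hydroxy-6-iodo-7-methoxy-4H-chromen-4-one
Conditions: BnMe3N+ ICl2− (1.05 equiv), CaCO3, CH2Cl2/MeOH, rt
Reagents that add atoms: benzyltrimethylammonium dichloroiodate, C[N+](C)(C)Cc1ccccc1.Cl[I-]Cl
Why: Electrophilic aromatic iodination in which the hydrogen-bonded 5-hydroxyl should direct iodine to its free ortho position C6 and not to C8, the known preference of 5-hydroxy-7-alkoxyflavones with this reagent, while CaCO3 scavenges HCl so that the MOM ethers on the less activated ring B survive.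

Step 6
Reactants: 11 2-[2,4-bis(methoxymethoxy)phenyl]-5-hydroxy-6-iodo-7-methoxy-4H-chromen-4-one
Product: 13 2-[2,4-bis(methoxymethoxy)phenyl]-6-iodo-7-methoxy-5-(methoxymethoxy)-4H-chromen-4-one, via sodium phenoxide 12 (not isolated)
Conditions: NaH, DMF, 0 °C; then MOMCl, 0 °C to rt
Reagents that add atoms: chloromethyl methyl ether (MOMCl), COCCl
Why: Williamson-type O-alkylation of the preformed sodium phenoxide, chosen because the chelated, iodine-flanked 5-hydroxyl is too unreactive for amine bases and must be masked before the lithiation.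

Step 7
Reactants: 13 2-[2,4-bis(methoxymethoxy)phenyl]-6-iodo-7-methoxy-5-(methoxymethoxy)-4H-chromen-4-one; 14 1-bromo-3-methylbut-2-ene
Product: 16 2-[2,4-bis(methoxymethoxy)phenyl]-6-iodo-7-methoxy-5-(methoxymethoxy)-3-(3-methylbut-2-en-1-yl)-4H-chromen-4-one, via 3-lithioflavone 15 (not isolated)
Conditions: LiN(i-Pr)2 (1.2 equiv), THF, −78 °C, short metalation; then 14, −78 to −40 °C
Reagents that add atoms: none
Why: Directed deprotonation of C3–H of the flavone by the lithium amide, the vinyl anion being stabilised by the adjacent C4 carbonyl and by chelation to the 2'-MOM oxygen, followed by SN2 alkylation with the allylic bromide; the C6 iodide has no ortho hydrogen, and the cold, short metalation is meant to limit iodine–lithium transfer and ring opening of the anion.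

Step 8
Reactants: 17 3-methylbutan-2-one
Product: 19 trimethyl[(3-methylbut-1-en-2-yl)oxy]silane, via lithium enolate 18 (not isolated)
Conditions: LiN(i-Pr)2, THF, −78 °C; then Me3SiCl, −78 °C to rt
Reagents that add atoms: chlorotrimethylsilane, C[Si](C)(C)Cl
Why: Kinetic deprotonation of the methyl group at −78 °C followed by O-silylation should give the less substituted silyl enol ether, which fixes in advance the α-carbon that will be arylated.

Step 9
Reactants: 16 2-[2,4-bis(methoxymethoxy)phenyl]-6-iodo-7-methoxy-5-(methoxymethoxy)-3-(3-methylbut-2-en-1-yl)-4H-chromen-4-one; 19 trimethyl[(3-methylbut-1-en-2-yl)oxy]silane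
Product: 21 2-[2,4-bis(methoxymethoxy)phenyl]-7-methoxy-5-(methoxymethoxy)-6-(3-methyl-2-oxobutyl)-3-(3-methylbut-2-en-1-yl)-4H-chromen-4-one, via tin enolate 20 (not isolated)
Conditions: Pd(OAc)2 (5 mol%), P(t-Bu)3 (10 mol%), Bu3SnF (1.5 equiv), toluene, 85 °C
Reagents that add atoms: none
Why: Palladium-catalysed α-arylation of a ketone through its tin enolate, in which Bu3SnF converts 19 into the stannyl enolate, zerovalent palladium inserts into the C6–I bond, and transmetalation with reductive elimination forges the C6–CH2 bond under neutral conditions that spare the pyranone, the MOM ethers and the unreactive trisubstituted prenyl alkene.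

Step 10
Reactants: 21 2-[2,4-bis(methoxymethoxy)phenyl]-7-methoxy-5-(methoxymethoxy)-6-(3-methyl-2-oxobutyl)-3-(3-methylbut-2-en-1-yl)-4H-chromen-4-one
Product: 22 2-(2,4-dihydroxyphenyl)-5-hydroxy-7-methoxy-6-(3-methyl-2-oxobutyl)-3-(3-methylbut-2-en-1-yl)-4H-chromen-4-one
Conditions: HCl (3 M aq.)/MeOH, 40 °C, stopped at full conversion
Reagents that add atoms: none
Why: Acid-catalysed acetal cleavage (methanolysis) of the three MOM ethers, the peri 5-ether going first, with dilute acid and mild temperature chosen so that the prenyl group is not hydrated or cyclised and the freed 5-hydroxyl does not condense with the side-chain ketone to a furan.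

**Compound list**

1 | 5-methoxybenzene-1,3-diol | COc1cc(O)cc(O)c1 | starting material
2 | 2-iodo-5-methoxybenzene-1,3-diol | COc1cc(O)c(I)c(O)c1 | intermediate
3 | 2,4-dihydroxybenzaldehyde | O=Cc1ccc(O)cc1O | starting material
4 | 2,4-bis(methoxymethoxy)benzaldehyde | COCOc1ccc(C=O)c(OCOC)c1 | intermediate
5 | 1-(2-diazoethenyl)-2,4-bis(methoxymethoxy)benzene | COCOc1ccc(C=C=[N+]=[N-])c(OCOC)c1 | intermediate
6 | 1-ethynyl-2,4-bis(methoxymethoxy)benzene | C#Cc1ccc(OCOC)cc1OCOC | intermediate
7 | carbon monoxide | [C-]#[O+] | starting material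
8 | 1-(2,6-dihydroxy-4-methoxyphenyl)-3-[2,4-bis(methoxymethoxy)phenyl]prop-2-yn-1-one | COc1cc(O)c(C(=O)C#Cc2ccc(OCOC)cc2OCOC)c(O)c1 | intermediate
9 | 3-(diethylamino)-1-(2,6-dihydroxy-4-methoxyphenyl)-3-[2,4-bis(methoxymethoxy)phenyl]prop-2-en-1-one (push–pull alkene, geometry not fixed) | CCN(CC)C(=CC(=O)c1c(O)cc(OC)cc1O)c1ccc(OCOC)cc1OCOC | intermediate
10 | 2-[2,4-bis(methoxymethoxy)phenyl]-5-hydroxy-7-methoxy-4H-chromen-4-one | COCOc1ccc(-c2cc(=O)c3c(O)cc(OC)cc3o2)c(OCOC)c1 | intermediate
11 | 2-[2,4-bis(methoxymethoxy)phenyl]-5-hydroxy-6-iodo-7-methoxy-4H-chromen-4-one | COCOc1ccc(-c2cc(=O)c3c(O)c(I)c(OC)cc3o2)c(OCOC)c1 | intermediate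
12 | sodium 2-[2,4-bis(methoxymethoxy)phenyl]-6-iodo-7-methoxy-4-oxo-4H-chromen-5-olate | COCOc1ccc(-c2cc(=O)c3c([O-])c(I)c(OC)cc3o2)c(OCOC)c1.[Na+] | intermediate
13 | 2-[2,4-bis(methoxymethoxy)phenyl]-6-iodo-7-methoxy-5-(methoxymethoxy)-4H-chromen-4-one | COCOc1ccc(-c2cc(=O)c3c(OCOC)c(I)c(OC)cc3o2)c(OCOC)c1 | intermediate
14 | 1-bromo-3-methylbut-2-ene (prenyl bromide) | CC(C)=CCBr | starting material
15 | {2-[2,4-bis(methoxymethoxy)phenyl]-6-iodo-7-methoxy-5-(methoxymethoxy)-4-oxo-4H-chromen-3-yl}lithium | COCOc1ccc(-c2oc3cc(OC)c(I)c(OCOC)c3c(=O)c2[Li])c(OCOC)c1 | intermediate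
16 | 2-[2,4-bis(methoxymethoxy)phenyl]-6-iodo-7-methoxy-5-(methoxymethoxy)-3-(3-methylbut-2-en-1-yl)-4H-chromen-4-one | COCOc1ccc(-c2oc3cc(OC)c(I)c(OCOC)c3c(=O)c2CC=C(C)C)c(OCOC)c1 | intermediate
17 | 3-methylbutan-2-one | CC(C)C(C)=O | starting material
18 | lithium 3-methylbut-1-en-2-olate | [Li]OC(=C)C(C)C | intermediate
19 | trimethyl[(3-methylbut-1-en-2-yl)oxy]silane | C=C(O[Si](C)(C)C)C(C)C | intermediate
20 | tributyl[(3-methylbut-1-en-2-yl)oxy]stannane | CCCC[Sn](CCCC)(CCCC)OC(=C)C(C)C | intermediate
21 | 2-[2,4-bis(methoxymethoxy)phenyl]-7-methoxy-5-(methoxymethoxy)-6-(3-methyl-2-oxobutyl)-3-(3-methylbut-2-en-1-yl)-4H-chromen-4-one | COCOc1ccc(-c2oc3cc(OC)c(CC(=O)C(C)C)c(OCOC)c3c(=O)c2CC=C(C)C)c(OCOC)c1 | intermediate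
22 | 2-(2,4-dihydroxyphenyl)-5-hydroxy-7-methoxy-6-(3-methyl-2-oxobutyl)-3-(3-methylbut-2-en-1-yl)-4H-chromen-4-one | COc1cc2oc(-c3ccc(O)cc3O)c(CC=C(C)C)c(=O)c2c(O)c1CC(=O)C(C)C | target

**Total step count:** 10.
**Longest linear sequence:** 8 steps (steps 2, 3, 4, 5, 6, 7, 9 and 10, from 3 to 22).

**Steps most likely to fail**

Step 4. The acylpalladium species may be intercepted by diethylamine (aminocarbonylation). The alkyne may couple without CO uptake and then close to a furan. The ynone may close 5-exo. Oxidative addition into the very electron-rich di-ortho-hydroxy iodide may be slow enough for reductive loss of iodine to dominate. The fallback sets out from 4 and returns at 10, building ring C without carbon monoxide by the chalcone route. Aldehyde 4 would be condensed (Claisen–Schmidt; KOH, EtOH/H2O, rt) with purchased 1-(2,6-dihydroxy-4-methoxyphenyl)ethan-1-one F1 to give (E)-1-(2,6-dihydroxy-4-methoxyphenyl)-3-[2,4-bis(methoxymethoxy)phenyl]prop-2-en-1-one F2. Oxa-Michael closure (NaOAc, EtOH, reflux) should give racemic 2-[2,4-bis(methoxymethoxy)phenyl]-5-hydroxy-7-methoxy-2,3-dihydro-4H-chromen-4-one F3. Dehydrogenation with I2 in pyridine at 90 °C, buffered so that the MOM ethers survive, should then give 10.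

Step 7. Iodine may be transferred from C6 of one molecule to the C3 carbanion of another (iodine–lithium exchange). The 3-lithio species may ring-open on warming, or the bromide may be attacked in SN2' fashion. The fallback sets out from 13 and returns at 22, removing the iodide before any carbanion is made. Iodide 13 would be coupled with 19 under the conditions of step 9 (through 20) to give 2-[2,4-bis(methoxymethoxy)phenyl]-7-methoxy-5-(methoxymethoxy)-6-(3-methyl-2-oxobutyl)-4H-chromen-4-one F4. Deprotonation of the benzylic ketone with KN(SiMe3)2 in THF at −78 °C should give potassium (Z)-1-{2-[2,4-bis(methoxymethoxy)phenyl]-7-methoxy-5-(methoxymethoxy)-4-oxo-4H-chromen-6-yl}-3-methylbut-1-en-2-olate F5. O-Silylation with t-BuMe2SiCl would mask the ketone as 2-[2,4-bis(methoxymethoxy)phenyl]-6-[(Z)-2-(tert-butyldimethylsilyloxy)-3-methylbut-1-en-1-yl]-7-methoxy-5-(methoxymethoxy)-4H-chromen-4-one F6 (mainly Z expected, geometry of no consequence). Lithiation with LiN(i-Pr)2 at −78 °C would give the 3-lithio derivative of F6, F7. Alkylation with 14 should give 2-[2,4-bis(methoxymethoxy)phenyl]-6-[(Z)-2-(tert-butyldimethylsilyloxy)-3-methylbut-1-en-1-yl]-7-methoxy-5-(methoxymethoxy)-3-(3-methylbut-2-en-1-yl)-4H-chromen-4-one F8. The conditions of step 10 would hydrolyse the silyl enol ether together with the MOM ethers and give 22 directly.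

Step 9. Oxidative addition and transmetalation at C6, which is flanked by two alkoxy groups, may be so slow that hydrodeiodination or consumption of the enolate outruns C–C coupling. The fallback sets out from 16 and returns at 21, reversing the polarity at C6. Iodine–magnesium exchange (i-PrMgCl·LiCl, THF, −30 °C, assisted by the ortho MOM oxygen) should give {2-[2,4-bis(methoxymethoxy)phenyl]-7-methoxy-5-(methoxymethoxy)-3-(3-methylbut-2-en-1-yl)-4-oxo-4H-chromen-6-yl}magnesium chloride F9. CuI-catalysed opening of purchased racemic 2-(propan-2-yl)oxirane F10 at its CH2 carbon would give racemic 2-[2,4-bis(methoxymethoxy)phenyl]-6-(2-hydroxy-3-methylbutyl)-7-methoxy-5-(methoxymethoxy)-3-(3-methylbut-2-en-1-yl)-4H-chromen-4-one F11. Oxidation with Dess–Martin periodinane (NaHCO3, CH2Cl2) removes the stereocentre and should give 21.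

**Further compounds**

F1 | step 4 | 1-(2,6-dihydroxy-4-methoxyphenyl)ethan-1-one (purchased) | CC(=O)c1c(O)cc(OC)cc1O
F2 | step 4 | (E)-1-(2,6-dihydroxy-4-methoxyphenyl)-3-[2,4-bis(methoxymethoxy)phenyl]prop-2-en-1-one | COCOc1ccc(/C=C/C(=O)c2c(O)cc(OC)cc2O)c(OCOC)c1
F3 | step 4 | rac-2-[2,4-bis(methoxymethoxy)phenyl]-5-hydroxy-7-methoxy-2,3-dihydro-4H-chromen-4-one | COCOc1ccc(C2CC(=O)c3c(O)cc(OC)cc3O2)c(OCOC)c1
F4 | step 7 | 2-[2,4-bis(methoxymethoxy)phenyl]-7-methoxy-5-(methoxymethoxy)-6-(3-methyl-2-oxobutyl)-4H-chromen-4-one | COCOc1ccc(-c2cc(=O)c3c(OCOC)c(CC(=O)C(C)C)c(OC)cc3o2)c(OCOC)c1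
F5 | step 7 | potassium (Z)-1-{2-[2,4-bis(methoxymethoxy)phenyl]-7-methoxy-5-(methoxymethoxy)-4-oxo-4H-chromen-6-yl}-3-methylbut-1-en-2-olate | COCOc1ccc(-c2cc(=O)c3c(OCOC)c(/C=C(\[O-])C(C)C)c(OC)cc3o2)c(OCOC)c1.[K+]
F6 | step 7 | 2-[2,4-bis(methoxymethoxy)phenyl]-6-[(Z)-2-(tert-butyldimethylsilyloxy)-3-methylbut-1-en-1-yl]-7-methoxy-5-(methoxymethoxy)-4H-chromen-4-one | COCOc1ccc(-c2cc(=O)c3c(OCOC)c(/C=C(\O[Si](C)(C)C(C)(C)C)C(C)C)c(OC)cc3o2)c(OCOC)c1
F7 | step 7 | {2-[2,4-bis(methoxymethoxy)phenyl]-6-[(Z)-2-(tert-butyldimethylsilyloxy)-3-methylbut-1-en-1-yl]-7-methoxy-5-(methoxymethoxy)-4-oxo-4H-chromen-3-yl}lithium | COCOc1ccc(-c2oc3cc(OC)c(/C=C(\O[Si](C)(C)C(C)(C)C)C(C)C)c(OCOC)c3c(=O)c2[Li])c(OCOC)c1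
F8 | step 7 | 2-[2,4-bis(methoxymethoxy)phenyl]-6-[(Z)-2-(tert-butyldimethylsilyloxy)-3-methylbut-1-en-1-yl]-7-methoxy-5-(methoxymethoxy)-3-(3-methylbut-2-en-1-yl)-4H-chromen-4-one | COCOc1ccc(-c2oc3cc(OC)c(/C=C(\O[Si](C)(C)C(C)(C)C)C(C)C)c(OCOC)c3c(=O)c2CC=C(C)C)c(OCOC)c1
F9 | step 9 | {2-[2,4-bis(methoxymethoxy)phenyl]-7-methoxy-5-(methoxymethoxy)-3-(3-methylbut-2-en-1-yl)-4-oxo-4H-chromen-6-yl}magnesium chloride | COCOc1ccc(-c2oc3cc(OC)c([Mg]Cl)c(OCOC)c3c(=O)c2CC=C(C)C)c(OCOC)c1
F10 | step 9 | rac-2-(propan-2-yl)oxirane (purchased) | CC(C)C1CO1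
F11 | step 9 | rac-2-[2,4-bis(methoxymethoxy)phenyl]-6-(2-hydroxy-3-methylbutyl)-7-methoxy-5-(methoxymethoxy)-3-(3-methylbut-2-en-1-yl)-4H-chromen-4-one | COCOc1ccc(-c2oc3cc(OC)c(CC(O)C(C)C)c(OCOC)c3c(=O)c2CC=C(C)C)c(OCOC)c1
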